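Readings and results were generated by integration with made-up constants; scatter was added.

Monday's run ends with 24% of target and 16% of isomer of the product, a share of target of 60.0%.

| flask | starting material | temperature | remark | time |
|---|---|---|---|---|
| Friday's | 0.38 M | 105 °C | run made earlier |  |
| Monday's | 0.56 M | 116 °C | run made earlier |  |
| beta | 0.75 M | 100 °C |  | 15 h |
| alpha | 0.75 M | 120 °C |  | 50 h |

| run | time / h | target / % | isomer of the product / % |
|---|---|---|---|
| Friday's | 0.667 | 0 | 0 |
| Friday's | 1.33 | 3 | 0 |
| Friday's | 2.00 | 0 | 1 |
| Friday's | 3.00 | 3 | 1 |
| Friday's | 5.00 | 6 | 3 |
| Friday's | 10.0 | 14 | 11 |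
| Monday's | 0.333 | 1 | 0 |
| Monday's | 0.833 | 0 | 0 |
| Monday's | 1.33 | 5 | 0 |
| Monday's | 2.50 | 10 | 6 |
| Monday's | 5.00 | 24 | 16 |

(scatter of a reading: 2 percentage points)

1. the winner by share of target in all that became target or isomer of the product; "neither" if no more than 2 percentage points parts them (beta / alpha / neither)
2. share of target in all that became target or isomer of the product, beta
3. share of target in all that became target or isomer of the product, alpha

- the earlier runs were read with a standard deviation of 2 percentage points

I put that share back into Friday's last reading, where it expects 15.0% of target against 14% read, a miss smaller than the scatter of one reading. So I go round once more and pool both last readings into 58.5%, the pooled target share, which is summed target over summed target and isomer of the product, the selectivity as these readings show it, good to about 3.1 points. I commit to it for beta and for alpha alike, so I expect neither to win.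

The forecast gives 61% for beta, 60% for alpha and so neither, holding that “Within this noise, share shows no clear dependence on temperature, concentration or conversion”.

The simulation gives 56.2% for beta and 56.9% for alpha, so neither, and my pooled share stands 2.3 points and 1.6 points above them, inside its scatter.

    intermediate A → intermediate B (k = 0.0420 h⁻¹, Ea = 123 kJ mol⁻¹)
    intermediate B → target (k = 0.280 h⁻¹, Ea = 111 kJ mol⁻¹)
    starting material → intermediate A (k = 0.240 h⁻¹, Ea = 109 kJ mol⁻¹)
    target ⇌ isomer of the product (K = 1.20, k = 0.260 h⁻¹, Ea = 116 kJ mol⁻¹, ΔH = −28.0 kJ mol⁻¹)
    2 starting material → self-condensation product (k = 0.190 L mol⁻¹ h⁻¹, Ea = 73.0 kJ mol⁻¹)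
    (constants at 100 °C)

In beta the relaxation half-life of target and isomer of the product, 1.45 h, is shorter than the 15 h of the run, yet at that time 39.6% of the charge still stands as intermediate A, and target and isomer of the product hold 10.5% and 8.23%. Left ten times as long, beta falls by 150 h to a share of 45.5%, while alpha still stands at 56.9% at 500 h. The repeat of beta at 115 °C gives 54.5%, which is 4 points under the pooled target share.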